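**Plan**

1. Eudesmane numbering is used: C5 is the ring-fusion carbinol carbon, C10 the ring-fusion carbon with the methyl, C3 the angeloyloxy carbon, C4 the methylene-bearing carbon, C7 the carbon with the acrylate, C8 the acetoxy carbon.
2. Retrosynthesis: first the ester and acrylate groups (back to a C12 silyl ether and a C8 ketone), then C3–O and C4=CH2 (from a 3-ene), then the ring-fusion bond C5–C10 (transannular carbonyl-ene of a ten-membered keto-olefin), then C7–C8 (anionic oxy-Cope), C5–C6 (alkenyllithium addition) and the two bonds of a Diels–Alder adduct.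
3. Forward: ring A is made first as a cyclohexenone, a dienyl unit is added and the ring is enlarged to a ten-membered carbocycle; one thermal step then closes rings A and B together, after which ring B and ring A are dressed.
4. Enabling feature: C5 and C10 belong to both six-membered rings and are joined by two four-carbon arcs (C4–C1 and C6–C9). Without their bond the skeleton is a cyclodecane in which a C5 ketone faces an E C9=C10 olefin; the allylic C8–H carries the future C8 oxygen, so hydrogen transfer leaves C8 as an enol ether (a masked ketone).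
5. Stereochemistry: an enantioselective Diels–Alder reaction sets the quaternary carbon; the chair oxy-Cope hands it to C7 and C8; the C8–H that must point into the ring in the ene transition state hands it back to C5 and C10 (trans fusion from the E olefin). C7 is then set by equilibration, C8 by equatorial hydride attack, C3 by hydroxyl-directed epoxidation followed by Mitsunobu inversion.

Key step: step 11

Assumption: the catalyst enantiomer in step 2 is the one that gives (1R)-4; if a first run showed the opposite sense, the mirror-image catalyst would be used and nothing else changes.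
Remark: the silyloxy centre of 4–7 is drawn as the endo adduct; it is erased in step 6, so its configuration does not matter.
Remark: compounds 1, 3, 9, 11, 25 and all reagents are taken as commercial.

**Step 1**
Reactants: 1 (2E)-2-methylbut-2-enal
Product: 2 tert-butyl{[(1E)-2-methylbuta-1,3-dien-1-yl]oxy}dimethylsilane
Conditions: TBSOTf, Et3N, Et2O, 0 °C to rt
Reagents that add atoms: tert-butyldimethylsilyl trifluoromethanesulfonate, CC(C)(C)[Si](C)(C)OS(=O)(=O)C(F)(F)F
Why: Silyl dienol ether formation; O-silylation of the s-trans enal and loss of a γ-methyl proton should give the 1E-configured 1-silyloxydiene.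

**Step 2**
Reactants: 2 tert-butyl{[(1E)-2-methylbuta-1,3-dien-1-yl]oxy}dimethylsilane; 3 methacrolein
Product: 4 (1R,2S)-2-{[tert-butyl(dimethyl)silyl]oxy}-1,3-dimethylcyclohex-3-ene-1-carbaldehyde
Conditions: oxazaborolidinium triflimide catalyst from (R)-α,α-diphenylprolinol, o-tolylboronic acid and HNTf2 (20 mol %), CH2Cl2, −78 °C
Reagents that add atoms: none
Why: Catalytic enantioselective Diels–Alder reaction of a 2-substituted acrolein; the 1-silyloxy group directs the "ortho" orientation and the catalyst-bound enal is attacked on one face, which sets the quaternary carbon.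

**Step 3**
Reactants: 4 (1R,2S)-2-{[tert-butyl(dimethyl)silyl]oxy}-1,3-dimethylcyclohex-3-ene-1-carbaldehyde
Product: 5 tert-butyl({(1S,6S)-6-[(E)-2-iodoethenyl]-2,6-dimethylcyclohex-2-en-1-yl}oxy)dimethylsilane
Conditions: CrCl2, CHI3, THF, 0 °C to rt
Reagents that add atoms: iodoform, IC(I)I
Why: Takai olefination of a hindered, non-enolisable aldehyde should give the E vinyl iodide selectively and brings in the carbon that becomes C8.

**Step 4**
Reactants: 5 tert-butyl({(1S,6S)-6-[(E)-2-iodoethenyl]-2,6-dimethylcyclohex-2-en-1-yl}oxy)dimethylsilane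
Product: 6 tert-butyl({(1S,6S)-6-[(E)-2-methoxyethenyl]-2,6-dimethylcyclohex-2-en-1-yl}oxy)dimethylsilane
Conditions: CuI (10 mol %), 3,4,7,8-tetramethyl-1,10-phenanthroline (20 mol %), Cs2CO3, MeOH, toluene, 80 °C
Reagents that add atoms: methanol, CO
Why: Copper-catalysed Ullmann-type C–O coupling of a vinyl iodide with an alcohol keeps the olefin geometry, so the E enol ether needed for the later stereochemical relay should be obtained geometrically pure.

**Step 5**
Reactants: 6 tert-butyl({(1S,6S)-6-[(E)-2-methoxyethenyl]-2,6-dimethylcyclohex-2-en-1-yl}oxy)dimethylsilane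
Product: 7 (1S,6S)-6-[(E)-2-methoxyethenyl]-2,6-dimethylcyclohex-2-en-1-ol
Conditions: Bu4NF, THF, 0 °C to rt
Reagents that add atoms: none
Why: Fluoride desilylation of the secondary allylic silyl ether; the enol ether is stable to these basic conditions.

**Step 6**
Reactants: 7 (1S,6S)-6-[(E)-2-methoxyethenyl]-2,6-dimethylcyclohex-2-en-1-ol
Product: 8 (6S)-6-[(E)-2-methoxyethenyl]-2,6-dimethylcyclohex-2-en-1-one
Conditions: Dess–Martin periodinane, NaHCO3, CH2Cl2, rt
Reagents that add atoms: none
Why: Buffered Dess–Martin oxidation of the allylic alcohol gives the enone without touching the acid-sensitive enol ether and removes the superfluous carbinol centre.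

**Step 7**
Reactants: 9 2-bromoprop-2-en-1-ol
Product: 10 [(2-bromoprop-2-en-1-yl)oxy](tert-butyl)dimethylsilane
Conditions: TBSCl, imidazole, DMF, rt
Reagents that add atoms: tert-butyldimethylsilyl chloride, CC(C)(C)[Si](C)(C)Cl
Why: Standard silylation of a primary allylic alcohol.

**Step 8**
Reactants: 10 [(2-bromoprop-2-en-1-yl)oxy](tert-butyl)dimethylsilane; 11 (E)-1,2-bis(tributylstannyl)ethene (2.5 equiv)
Product: 12 tert-butyldimethyl{[(3E)-2-methylidene-4-(tributylstannyl)but-3-en-1-yl]oxy}silane
Conditions: Pd(PPh3)4 (5 mol %), toluene, 90 °C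
Reagents that add atoms: none
Why: Stille coupling of the vinyl bromide with one tin terminus of the excess bis-stannane should give the E dienylstannane with retention of geometry.

**Step 9**
Reactants: 12 tert-butyldimethyl{[(3E)-2-methylidene-4-(tributylstannyl)but-3-en-1-yl]oxy}silane; 8 (6S)-6-[(E)-2-methoxyethenyl]-2,6-dimethylcyclohex-2-en-1-one
Product: 14 (1S,6S)-1-[(1E)-3-({[tert-butyl(dimethyl)silyl]oxy}methyl)buta-1,3-dien-1-yl]-6-[(E)-2-methoxyethenyl]-2,6-dimethylcyclohex-2-en-1-ol, via dienyllithium 13 (not isolated)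
Conditions: MeLi, THF, −78 °C; then 8, −78 to −40 °C; NH4Cl (aq.)
Reagents that add atoms: none
Why: Tin–lithium exchange gives the E dienyllithium with retention, which should add 1,2 to the enone on the face anti to the pseudo-axial methoxyvinyl group, placing the two alkenyl groups trans; a minor cis isomer would be removed by chromatography.

**Step 10**
Reactants: 14 (1S,6S)-1-[(1E)-3-({[tert-butyl(dimethyl)silyl]oxy}methyl)buta-1,3-dien-1-yl]-6-[(E)-2-methoxyethenyl]-2,6-dimethylcyclohex-2-en-1-ol
Product: 17 (2Z,6E,8R,9S)-9-[3-({[tert-butyl(dimethyl)silyl]oxy})prop-1-en-2-yl]-8-methoxy-2,6-dimethylcyclodeca-2,6-dien-1-one, via potassium alkoxide 15 (not isolated), via potassium dienolate 16 (not isolated)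
Conditions: KH, 18-crown-6, THF, 0 °C to rt; NH4Cl (aq.), −78 °C
Reagents that add atoms: none
Why: Anionic oxy-Cope rearrangement through the one chair that keeps both ring bonds equatorial; it cleaves the ring bond between the carbinol and the quaternary carbon, forms C7–C8, gives the E C9=C10 olefin and turns the quaternary centre into the C7 (S) and C8 (R) centres, and cold protonation of the dienolate gives the isolable ten-membered dienone.

**Step 11**
Reactants: 17 (2Z,6E,8R,9S)-9-[3-({[tert-butyl(dimethyl)silyl]oxy})prop-1-en-2-yl]-8-methoxy-2,6-dimethylcyclodeca-2,6-dien-1-one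
Product: 18 12-[(tert-butyldimethylsilyl)oxy]-8-methoxy-7-epi-eudesma-3,8,11(13)-trien-5α-ol (10β-methyl; C7 side chain α)
Conditions: toluene (0.01 M), BHT, base-washed sealed tube, 170 °C
Reagents that add atoms: none
Why: Proposed new method: on heating, the C5 ketone and the E C9=C10 olefin of 17, which face each other across the ten-membered ring, should react in a concerted transannular carbonyl-ene reaction in which C10 bonds to C5 while the carbonyl oxygen takes the allylic C8 hydrogen, so that the C5 carbinol, the C10 quaternary carbon and a C8 methyl enol ether arise together. The closest known reaction type is the thermal transannular carbonyl-ene cyclisation of (E)-cyclodec-5-enones to ring-fusion decalinols; what has not been shown is bond formation at the methyl-bearing olefin carbon together with transfer of an alkoxy-substituted hydrogen. Both six-membered rings close through the same 1,6-transannular bond: ring B passes through a boat with C5 and C8 at bow and stern carrying the oxygen and the migrating hydrogen (a bicyclo[2.2.2]-like array), and ring A closes as a cyclohexene half-chair. The E olefin geometry places the C10 methyl anti to the C5 oxygen (trans fusion), and the absolute sense is fixed by the C8 stereocentre, whose hydrogen must point into the ring while the C7 side chain sits equatorial on the boat. The selectivity needed is C5–C10 bonding over C5–C9 bonding (hydrogen from the C10 methyl, hydroazulene) and over Cope rearrangement of the 1,5-dienes; it should be secured by the two five-bond bridges that hold C5 over C10, by the weak C–H bond next to the methoxy group and by acid-free conditions that keep the process concerted.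

**Step 12**
Reactants: 18 12-[(tert-butyldimethylsilyl)oxy]-8-methoxy-7-epi-eudesma-3,8,11(13)-trien-5α-ol
Product: 20 12-[(tert-butyldimethylsilyl)oxy]-5α-hydroxyeudesma-3,11(13)-dien-8-one (C7 side chain β), via 7-epi ketone 19 (not isolated)
Conditions: oxalic acid, THF/H2O, 0 °C; then DBU (0.3 equiv), rt, short exposure
Reagents that add atoms: water, O
Why: Acid hydrolysis of the enol ether gives the C8 ketone, and the axial C7 side chain (1,3-diaxial to the 5α-OH) is then epimerised through the dienolate, whose kinetic α-protonation should return the β,γ-unsaturated ketone with the side chain equatorial.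

**Step 13**
Reactants: 20 12-[(tert-butyldimethylsilyl)oxy]-5α-hydroxyeudesma-3,11(13)-dien-8-one
Product: 21 12-[(tert-butyldimethylsilyl)oxy]eudesma-3,11(13)-diene-5α,8β-diol
Conditions: LiBH(s-Bu)3, THF, −78 °C; NaOH, H2O2
Reagents that add atoms: none
Why: Substrate-controlled ketone reduction; the bulky hydride should attack from the equatorial α direction because the axial β path is blocked by the C10 methyl, giving the axial 8β-alcohol cis to the C7 side chain.

**Step 14**
Reactants: 21 12-[(tert-butyldimethylsilyl)oxy]eudesma-3,11(13)-diene-5α,8β-diol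
Product: 22 8β-acetoxy-12-[(tert-butyldimethylsilyl)oxy]eudesma-3,11(13)-dien-5α-ol
Conditions: Ac2O, DMAP, pyridine, rt
Reagents that add atoms: acetic anhydride, CC(=O)OC(C)=O
Why: DMAP-catalysed acetylation of the secondary alcohol; the tertiary C5 alcohol does not react.

**Step 15**
Reactants: 22 8β-acetoxy-12-[(tert-butyldimethylsilyl)oxy]eudesma-3,11(13)-dien-5α-ol
Product: 23 8β-acetoxy-3α,4α-epoxy-12-[(tert-butyldimethylsilyl)oxy]eudesm-11(13)-en-5α-ol
Conditions: VO(acac)2 (5 mol %), t-BuOOH, CH2Cl2, 0 °C to rt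
Reagents that add atoms: tert-butyl hydroperoxide, CC(C)(C)OO
Why: Hydroxyl-directed vanadium-catalysed epoxidation of the tertiary allylic alcohol should deliver oxygen syn to the 5α-OH and leave the undirected side-chain olefin alone.

**Step 16**
Reactants: 23 8β-acetoxy-3α,4α-epoxy-12-[(tert-butyldimethylsilyl)oxy]eudesm-11(13)-en-5α-ol
Product: 24 8β-acetoxy-12-[(tert-butyldimethylsilyl)oxy]eudesma-4(15),11(13)-diene-3α,5α-diol
Conditions: Cp2TiCl2, Mn, THF, rt
Reagents that add atoms: none
Why: Radical epoxide-to-allylic-alcohol isomerisation; Cp2TiCl (trivalent titanium, made in the flask) opens the tertiary C4–O bond and the C4 radical loses a hydrogen atom from the methyl group, since C5 carries none, giving the exocyclic olefin and the 3α-alcohol.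

**Step 17**
Reactants: 24 8β-acetoxy-12-[(tert-butyldimethylsilyl)oxy]eudesma-4(15),11(13)-diene-3α,5α-diol; 25 angelic acid
Product: 26 8β-acetoxy-3β-angeloyloxy-12-[(tert-butyldimethylsilyl)oxy]eudesma-4(15),11(13)-dien-5α-ol
Conditions: PPh3, DIAD, toluene, 0 °C to rt
Reagents that add atoms: angelic acid, C/C=C(/C)C(=O)O
Why: Mitsunobu esterification should invert the axial allylic C3 carbinol to the equatorial 3β-angelate under nearly neutral conditions, while the tertiary C5 alcohol cannot react.

**Step 18**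
Reactants: 26 8β-acetoxy-3β-angeloyloxy-12-[(tert-butyldimethylsilyl)oxy]eudesma-4(15),11(13)-dien-5α-ol
Product: 27 8β-acetoxy-3β-angeloyloxyeudesma-4(15),11(13)-diene-5α,12-diol
Conditions: HF·pyridine, pyridine, THF, 0 °C
Reagents that add atoms: none
Why: Buffered fluoride desilylation of the primary silyl ether; both esters and the tertiary allylic alcohol tolerate it.

**Step 19**
Reactants: 27 8β-acetoxy-3β-angeloyloxyeudesma-4(15),11(13)-diene-5α,12-diol
Product: 29 8β-acetoxy-3β-angeloyloxy-5α-hydroxyeudesma-4(15),11(13)-dien-12-oic acid, via enal 28 (not isolated)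
Conditions: TEMPO (10 mol %), PhI(OAc)2, CH2Cl2, rt; then NaClO2, NaH2PO4, 2-methylbut-2-ene, t-BuOH/H2O, 0 °C
Reagents that add atoms: sodium chlorite, [Na+].[O-]Cl=O
Why: Oxoammonium oxidation of the primary allylic alcohol to the enal followed by Pinnick oxidation; the scavenger protects the olefins and the tertiary alcohol is inert.

**Step 20**
Reactants: 29 8β-acetoxy-3β-angeloyloxy-5α-hydroxyeudesma-4(15),11(13)-dien-12-oic acid
Product: 30 methyl 8β-acetoxy-3β-angeloyloxy-5α-hydroxyeudesma-4(15),11(13)-dien-12-oate (CNP0179024.1)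
Conditions: Me3SiCHN2, MeOH/toluene, 0 °C
Reagents that add atoms: (trimethylsilyl)diazomethane, C[Si](C)(C)C=[N+]=[N-]
Why: Methyl ester formation with a diazoalkane is neutral, so the angelate geometry, the acetate and the tertiary allylic alcohol should survive.

**Compound list**

1 | (2E)-2-methylbut-2-enal | C/C=C(\C)C=O | starting material
2 | tert-butyl{[(1E)-2-methylbuta-1,3-dien-1-yl]oxy}dimethylsilane | C=C/C(C)=C/O[Si](C)(C)C(C)(C)C | intermediate
3 | methacrolein | CC(=C)C=O | starting material
4 | (1R,2S)-2-{[tert-butyl(dimethyl)silyl]oxy}-1,3-dimethylcyclohex-3-ene-1-carbaldehyde | C[C@@]1(C=O)CCC=C(C)[C@@H]1O[Si](C)(C)C(C)(C)C | intermediate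
5 | tert-butyl({(1S,6S)-6-[(E)-2-iodoethenyl]-2,6-dimethylcyclohex-2-en-1-yl}oxy)dimethylsilane | C[C@@]1(/C=C/I)CCC=C(C)[C@@H]1O[Si](C)(C)C(C)(C)C | intermediate
6 | tert-butyl({(1S,6S)-6-[(E)-2-methoxyethenyl]-2,6-dimethylcyclohex-2-en-1-yl}oxy)dimethylsilane | C[C@@]1(/C=C/OC)CCC=C(C)[C@@H]1O[Si](C)(C)C(C)(C)C | intermediate
7 | (1S,6S)-6-[(E)-2-methoxyethenyl]-2,6-dimethylcyclohex-2-en-1-ol | C[C@@]1(/C=C/OC)CCC=C(C)[C@@H]1O | intermediate
8 | (6S)-6-[(E)-2-methoxyethenyl]-2,6-dimethylcyclohex-2-en-1-one | C[C@@]1(/C=C/OC)CCC=C(C)C1=O | intermediate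
9 | 2-bromoprop-2-en-1-ol | OCC(Br)=C | starting material
10 | [(2-bromoprop-2-en-1-yl)oxy](tert-butyl)dimethylsilane | C=C(Br)CO[Si](C)(C)C(C)(C)C | intermediate
11 | (E)-1,2-bis(tributylstannyl)ethene | CCCC[Sn](CCCC)(CCCC)/C=C/[Sn](CCCC)(CCCC)CCCC | starting material
12 | tert-butyldimethyl{[(3E)-2-methylidene-4-(tributylstannyl)but-3-en-1-yl]oxy}silane | C=C(CO[Si](C)(C)C(C)(C)C)/C=C/[Sn](CCCC)(CCCC)CCCC | intermediate
13 | (1E)-3-({[tert-butyl(dimethyl)silyl]oxy}methyl)buta-1,3-dien-1-yllithium | [Li]/C=C/C(=C)CO[Si](C)(C)C(C)(C)C | intermediate (not isolated)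
14 | (1S,6S)-1-[(1E)-3-({[tert-butyl(dimethyl)silyl]oxy}methyl)buta-1,3-dien-1-yl]-6-[(E)-2-methoxyethenyl]-2,6-dimethylcyclohex-2-en-1-ol | C=C(CO[Si](C)(C)C(C)(C)C)/C=C/[C@]1(O)C(C)=CCC[C@@]1(C)/C=C/OC | intermediate
15 | potassium alkoxide of 14 | C=C(CO[Si](C)(C)C(C)(C)C)/C=C/[C@]1([O-])C(C)=CCC[C@@]1(C)/C=C/OC.[K+] | intermediate (not isolated)
16 | potassium dienolate of 17 | C=C(CO[Si](C)(C)C(C)(C)C)[C@@H]1/C=C(\[O-])/C(C)=C\CC/C(C)=C/[C@H]1OC.[K+] | intermediate (not isolated)
17 | (2Z,6E,8R,9S)-9-[3-({[tert-butyl(dimethyl)silyl]oxy})prop-1-en-2-yl]-8-methoxy-2,6-dimethylcyclodeca-2,6-dien-1-one | C=C(CO[Si](C)(C)C(C)(C)C)[C@@H]1CC(=O)/C(C)=C\CC/C(C)=C/[C@H]1OC | intermediate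
18 | 12-[(tert-butyldimethylsilyl)oxy]-8-methoxy-7-epi-eudesma-3,8,11(13)-trien-5α-ol | C=C(CO[Si](C)(C)C(C)(C)C)[C@@H]1C[C@@]2(O)C(C)=CCC[C@]2(C)C=C1OC | intermediate
19 | 12-[(tert-butyldimethylsilyl)oxy]-5α-hydroxy-7-epi-eudesma-3,11(13)-dien-8-one | C=C(CO[Si](C)(C)C(C)(C)C)[C@@H]1C[C@@]2(O)C(C)=CCC[C@]2(C)CC1=O | intermediate (not isolated)
20 | 12-[(tert-butyldimethylsilyl)oxy]-5α-hydroxyeudesma-3,11(13)-dien-8-one | C=C(CO[Si](C)(C)C(C)(C)C)[C@H]1C[C@@]2(O)C(C)=CCC[C@]2(C)CC1=O | intermediate
21 | 12-[(tert-butyldimethylsilyl)oxy]eudesma-3,11(13)-diene-5α,8β-diol | C=C(CO[Si](C)(C)C(C)(C)C)[C@H]1C[C@@]2(O)C(C)=CCC[C@]2(C)C[C@H]1O | intermediate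
22 | 8β-acetoxy-12-[(tert-butyldimethylsilyl)oxy]eudesma-3,11(13)-dien-5α-ol | C=C(CO[Si](C)(C)C(C)(C)C)[C@H]1C[C@@]2(O)C(C)=CCC[C@]2(C)C[C@H]1OC(C)=O | intermediate
23 | 8β-acetoxy-3α,4α-epoxy-12-[(tert-butyldimethylsilyl)oxy]eudesm-11(13)-en-5α-ol | C=C(CO[Si](C)(C)C(C)(C)C)[C@H]1C[C@@]2(O)[C@]3(C)O[C@@H]3CC[C@]2(C)C[C@H]1OC(C)=O | intermediate
24 | 8β-acetoxy-12-[(tert-butyldimethylsilyl)oxy]eudesma-4(15),11(13)-diene-3α,5α-diol | C=C(CO[Si](C)(C)C(C)(C)C)[C@H]1C[C@@]2(O)C(=C)[C@H](O)CC[C@]2(C)C[C@H]1OC(C)=O | intermediate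
25 | angelic acid, (2Z)-2-methylbut-2-enoic acid | C/C=C(/C)C(=O)O | starting material
26 | 8β-acetoxy-3β-angeloyloxy-12-[(tert-butyldimethylsilyl)oxy]eudesma-4(15),11(13)-dien-5α-ol | C=C(CO[Si](C)(C)C(C)(C)C)[C@H]1C[C@@]2(O)C(=C)[C@@H](OC(=O)/C(C)=C\C)CC[C@]2(C)C[C@H]1OC(C)=O | intermediate
27 | 8β-acetoxy-3β-angeloyloxyeudesma-4(15),11(13)-diene-5α,12-diol | C=C(CO)[C@H]1C[C@@]2(O)C(=C)[C@@H](OC(=O)/C(C)=C\C)CC[C@]2(C)C[C@H]1OC(C)=O | intermediate
28 | 8β-acetoxy-3β-angeloyloxy-5α-hydroxyeudesma-4(15),11(13)-dien-12-al | C=C(C=O)[C@H]1C[C@@]2(O)C(=C)[C@@H](OC(=O)/C(C)=C\C)CC[C@]2(C)C[C@H]1OC(C)=O | intermediate (not isolated)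
29 | 8β-acetoxy-3β-angeloyloxy-5α-hydroxyeudesma-4(15),11(13)-dien-12-oic acid | C=C(C(=O)O)[C@H]1C[C@@]2(O)C(=C)[C@@H](OC(=O)/C(C)=C\C)CC[C@]2(C)C[C@H]1OC(C)=O | intermediate
30 | methyl 8β-acetoxy-3β-angeloyloxy-5α-hydroxyeudesma-4(15),11(13)-dien-12-oate | C=C(C(=O)OC)[C@H]1C[C@@]2(O)C(=C)[C@@H](OC(=O)/C(C)=C\C)CC[C@]2(C)C[C@H]1OC(C)=O | target

**Totals**

Total steps: 20. Longest linear sequence: 18 (steps 1–6 and 9–20).

**Steps most likely to fail**

Step 11 (carries the label). What may go wrong: the carbonyl carbon bonds to C9 instead of C10 with hydrogen transfer from the C10 methyl (the electronically preferred sense, giving a hydroazulene); the conjugated ketone proves too weak an enophile; or Cope rearrangement of the 1,5-dienes intervenes at the required temperature. The fallback uses known chemistry and closes ring B stepwise at C7–C8 while keeping the C5–C10 bond of ring A. It sets out from diene 2 and returns at ketone 20. Because the quaternary centre is then kept instead of relayed, the mirror-image catalyst is used in the Diels–Alder reaction with 3 to give mirror-image aldehyde F1. Wittig methoxymethylenation (Ph3P=CHOMe; geometry is irrelevant here) gives enol ether F2, Bu4NF gives alcohol F3 and Dess–Martin oxidation gives enone F4. Allylbarium chloride F5 (from the TBS ether of (2Z)-4-chloro-2-methylbut-2-en-1-ol and activated barium; α-selective with retention of olefin geometry) adds to the ketone anti to the methoxyvinyl group to give tertiary alcohol F6. Mild aqueous acid unmasks the aldehyde, which rests as lactol F7. Heating (toluene, 180 °C) should let the open hydroxy-aldehyde close ring B by an intramolecular carbonyl-ene reaction of the citronellal-to-isopulegol kind, the hydrogen coming from the methyl trans to the tether, to give diol F8 with the side chain equatorial. Dess–Martin oxidation of the secondary alcohol then gives 20.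

Step 12. What may go wrong: during base equilibration at C7 the side-chain double bond migrates into conjugation with the C8 ketone (the thermodynamic sink), or epimerisation stays incomplete. The fallback replaces equilibration by a kinetically controlled protonation. It sets out from 18 and returns at 20: hydrolysis alone gives 19, which is isolated; Me3SiOTf and Et3N convert it into bis-silyl dienol ether F9 (C8 enol ether towards C7, C5 alcohol silylated); Bu4NF buffered with AcOH at −78 °C then protonates C7 axially from the α face and frees the C5 alcohol, giving 20.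

Step 17. What may go wrong: phosphine-mediated Z to E isomerisation of the angelate, SN2' attack at the exocyclic methylene, or elimination instead of inversion at the hindered axial carbinol. The fallback separates inversion from acylation. It sets out from 24 and returns at 26: MnO2 oxidises the allylic alcohol to enone F10; Me4NBH(OAc)3, bound to the 5α-hydroxyl, delivers hydride to the α face to give 3β-alcohol F11; angelic acid is activated as mixed anhydride F12 with 2,4,6-trichlorobenzoyl chloride and Et3N, and acylation in toluene at 80 °C gives 26.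

**Further compounds**

F1 | step 11 | (1S,2R)-2-{[tert-butyl(dimethyl)silyl]oxy}-1,3-dimethylcyclohex-3-ene-1-carbaldehyde | C[C@]1(C=O)CCC=C(C)[C@H]1O[Si](C)(C)C(C)(C)C
F2 | step 11 | tert-butyl{[(1R,6R)-6-(2-methoxyethenyl)-2,6-dimethylcyclohex-2-en-1-yl]oxy}dimethylsilane (E/Z mixture) | C[C@]1(C=COC)CCC=C(C)[C@H]1O[Si](C)(C)C(C)(C)C
F3 | step 11 | (1R,6R)-6-(2-methoxyethenyl)-2,6-dimethylcyclohex-2-en-1-ol (E/Z mixture) | C[C@]1(C=COC)CCC=C(C)[C@H]1O
F4 | step 11 | (6R)-6-(2-methoxyethenyl)-2,6-dimethylcyclohex-2-en-1-one (E/Z mixture) | C[C@]1(C=COC)CCC=C(C)C1=O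
F5 | step 11 | [(2Z)-4-{[tert-butyl(dimethyl)silyl]oxy}-3-methylbut-2-en-1-yl]barium chloride | Cl[Ba]C/C=C(/C)CO[Si](C)(C)C(C)(C)C
F6 | step 11 | 1-[(2Z)-4-{[tert-butyl(dimethyl)silyl]oxy}-3-methylbut-2-en-1-yl]-6-(2-methoxyethenyl)-2,6-dimethylcyclohex-2-en-1-ol (allyl group trans to methoxyvinyl) | COC=C[C@@]1(C)CCC=C(C)[C@]1(O)C/C=C(/C)CO[Si](C)(C)C(C)(C)C
F7 | step 11 | lactol of the corresponding hydroxy-aldehyde (cis-fused 2-hydroxytetrahydrofuran) | OC1C[C@@]2(C)CCC=C(C)[C@@]2(C/C=C(/C)CO[Si](C)(C)C(C)(C)C)O1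
F8 | step 11 | 12-[(tert-butyldimethylsilyl)oxy]eudesma-3,11(13)-diene-5α,8α-diol | C=C(CO[Si](C)(C)C(C)(C)C)[C@H]1C[C@@]2(O)C(C)=CCC[C@]2(C)C[C@@H]1O
F9 | step 12 | 12-[(tert-butyldimethylsilyl)oxy]-5α,8-bis(trimethylsilyloxy)eudesma-3,7,11(13)-triene | C=C(CO[Si](C)(C)C(C)(C)C)C1=C(O[Si](C)(C)C)C[C@@]2(C)CCC=C(C)[C@]2(O[Si](C)(C)C)C1
F10 | step 17 | 8β-acetoxy-12-[(tert-butyldimethylsilyl)oxy]-5α-hydroxyeudesma-4(15),11(13)-dien-3-one | C=C(CO[Si](C)(C)C(C)(C)C)[C@H]1C[C@@]2(O)C(=C)C(=O)CC[C@]2(C)C[C@H]1OC(C)=O
F11 | step 17 | 8β-acetoxy-12-[(tert-butyldimethylsilyl)oxy]eudesma-4(15),11(13)-diene-3β,5α-diol | C=C(CO[Si](C)(C)C(C)(C)C)[C@H]1C[C@@]2(O)C(=C)[C@@H](O)CC[C@]2(C)C[C@H]1OC(C)=O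
F12 | step 17 | angelic 2,4,6-trichlorobenzoic anhydride | C/C=C(/C)C(=O)OC(=O)c1c(Cl)cc(Cl)cc1Cl
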